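The retrosynthesis (benzofuranone numbering O1, C2, C3, C3a, C4–C7, C7a) cuts O1–C2 (lactonisation), C7a–O1 (back to C7a–Br, then C7a–H), C3a–C3 (back to C3a–I plus an α-stannyl cinnamate), and last C5–C(acyl) together with C6–O.
The enabling feature is that C4, C5, C6 and C7 of the benzene ring carry methoxy, acyl, hydroxyl and oxygen in an unbroken row. The acyl carbon on C5 and the oxygen on C6 add up to one molecule of 3-phenylpropanoic acid, and their outer neighbours, the oxygens on C4 and C7, are para to each other. The C5≡C6 aryne is therefore the mirror-symmetric 3,6-dimethoxybenzyne.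
In the forward direction the benzene ring is bought as 2,5-dimethoxyphenol and made into the silylaryl triflate, and the insertion sets C4–C7. The C7 methyl, now part of a guaiacol, is removed oxidatively and the catechol is tied up as a ketal. C3a is iodinated and coupled, C7a (the last C–H) is brominated and hydroxylated, and acid then closes the five-membered lactone (the only ring built) and frees the catechol.
There is no stereocentre. The Z alkene (phenyl cis to C2=O) comes from syn hydrostannylation of methyl phenylpropiolate and retention in the Stille coupling, and it is also the isomer that keeps phenyl away from the C4 methoxy group.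

Key step: step 4

Remark: the target is achiral, so "single enantiomer" is read as the single Z isomer of the exocyclic alkene drawn in the SMILES. Ring positions of intermediates are named by the target atom they become.

Step 1
Reactants: 1 2,5-dimethoxyphenol
Product: 2 2,5-dimethoxyphenyl N-isopropylcarbamate
Conditions: i-PrNCO (1.5 equiv), Et3N (0.2 equiv), CH2Cl2, rt
Reagents that add atoms: isopropyl isocyanate CC(C)N=C=O
Why: Base-catalysed addition of a phenol to an isocyanate (carbamoylation) is clean and gives a secondary carbamate that directs lithiation once N-silylated and can later be removed with mild base.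

Step 2
Reactants: 2 2,5-dimethoxyphenyl N-isopropylcarbamate
Product: 6 3,6-dimethoxy-2-(trimethylsilyl)phenyl N-isopropylcarbamate, via N-TBS carbamate 3 (not isolated), via aryllithium 4 (not isolated), via N-TBS C-TMS carbamate 5 (not isolated)
Conditions: TBSOTf (1.1 equiv), TMEDA (1.1 equiv), Et2O, 0 °C to rt; then TMEDA (2 equiv), n-BuLi (2.2 equiv), −78 °C; then TMSCl (3 equiv), −78 °C to rt; aq NaHSO4
Reagents that add atoms: chlorotrimethylsilane C[Si](C)(C)Cl; TBSOTf CC(C)(C)[Si](C)(C)OS(=O)(=O)C(F)(F)F (its silyl group is present only in 3, 4 and 5)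
Why: In this directed ortho-metalation the N–H is masked in situ, the one position lying between the carbamate and a methoxy group is deprotonated under the cooperative effect of both, the aryllithium is silylated, and the labile N–Si bond is lost in the acidic work-up.

Step 3
Reactants: 6 3,6-dimethoxy-2-(trimethylsilyl)phenyl N-isopropylcarbamate
Product: 8 3,6-dimethoxy-2-(trimethylsilyl)phenyl trifluoromethanesulfonate, via 2-silylphenol 7 (not isolated)
Conditions: DBU (1.5 equiv), Et2NH (1.2 equiv), MeCN, 40 °C; then PhNTf2 (1.5 equiv), rt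
Reagents that add atoms: N-phenylbis(trifluoromethanesulfonimide) O=S(=O)(N(c1ccccc1)S(=O)(=O)C(F)(F)F)C(F)(F)F
Why: DBU triggers E1cB loss of isopropyl isocyanate (scavenged by diethylamine) and the phenoxide is triflated in the same pot with a mild triflyl donor, so the protodesilylation-prone silylphenol is never isolated.

Step 4
Reactants: 8 3,6-dimethoxy-2-(trimethylsilyl)phenyl trifluoromethanesulfonate (1.0 equiv); 9 3-phenylpropanoic acid (1.2 equiv)
Product: 13 1-(2-hydroxy-3,6-dimethoxyphenyl)-3-phenylpropan-1-one (2'-hydroxy-3',6'-dimethoxydihydrochalcone), via 3,6-dimethoxybenzyne 10 (not isolated), via ortho-caesiated aryl ester 11 (not isolated), via benzoxetene alkoxide 12 (not isolated)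
Conditions: CsF (4 equiv, dried), THF (0.02 M), sealed tube, 125 °C, 24 h; aq NH4Cl
Reagents that add atoms: none
Why: Fluoride strips the silyl group of 8 and triflate departs to give aryne 10, and the caesium carboxylate of 9 adds through oxygen to one aryne carbon (C6–O bond) to give the ortho-metalated aryl ester 11. The aryl anion then attacks its own ester carbonyl in a 4-exo-trig closure to the benzoxetene alkoxide 12, whose ring C–O bond breaks at once, so the acyl carbon ends on C5 (C5–C(acyl) bond), the oxygen stays on C6 as a chelated phenoxide, and no ring remains in 13. The closest known reaction type is the insertion of arynes from o-silylaryl triflates into the C–O bond of carboxylic acids in hot THF, which is mechanistically an anionic Fries-type O-to-C acyl shift. No stereocentre is formed. Regioselectivity is not required, because 10 has a mirror plane through the midpoint of the triple bond and each aryne carbon has a methoxy neighbour, so either mode of addition gives the same 13 with methoxy, acyl, hydroxyl and methoxy in a row. What is required is chemoselectivity for acyl transfer over protonation of 11 and over arylation of the product phenoxide: excess dry CsF keeps 9 as its salt, high temperature and high dilution in an aprotic solvent favour the intramolecular step, and the phenoxide of 13 is flanked on both sides and tied to the ketone.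

Step 5
Reactants: 13 1-(2-hydroxy-3,6-dimethoxyphenyl)-3-phenylpropan-1-one
Product: 15 1-(2,3-dihydroxy-6-methoxyphenyl)-3-phenylpropan-1-one, via o-quinone 14 (not isolated)
Conditions: IBX (1.2 equiv), DMF, rt, dark; then aq Na2S2O4, rt
Reagents that add atoms: 2-iodoxybenzoic acid (IBX) O=C1OI(=O)(O)c2ccccc12
Why: In this oxidative demethylation of a 2-methoxyphenol by a λ5-iodane the phenol binds to iodine, oxygen is delivered to the ortho carbon bearing OMe (the other ortho carbon carries the acyl group), methanol is lost to give a push-pull-stabilised 4-methoxy-o-quinone that dithionite reduces to the catechol, and the C4 methoxy group, which has no free phenol beside it, is not touched.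

Step 6
Reactants: 15 1-(2,3-dihydroxy-6-methoxyphenyl)-3-phenylpropan-1-one
Product: 16 1-(5-methoxy-2,2-diphenyl-1,3-benzodioxol-4-yl)-3-phenylpropan-1-one
Conditions: Ph2CCl2 (1.5 equiv), K2CO3 (3 equiv), MeCN, reflux, argon
Reagents that add atoms: dichlorodiphenylmethane ClC(Cl)(c1ccccc1)c1ccccc1
Why: Double O-alkylation of a catechol with a gem-dichloride (diphenylmethylene ketal formation), familiar for 2,3-dihydroxybenzoyl systems, ties both phenols into one base-stable, acid-labile five-membered ring.

Step 7
Reactants: 16 1-(5-methoxy-2,2-diphenyl-1,3-benzodioxol-4-yl)-3-phenylpropan-1-one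
Product: 17 1-(6-iodo-5-methoxy-2,2-diphenyl-1,3-benzodioxol-4-yl)-3-phenylpropan-1-one
Conditions: NIS (1.1 equiv), TFA (0.3 equiv), MeCN, rt, dark
Reagents that add atoms: N-iodosuccinimide O=C1CCC(=O)N1I
Why: Electrophilic aromatic iodination goes to future C3a, which is para to the C6 oxygen and ortho to the methoxy group, whereas future C7a is para to the acyl group and activated by only one oxygen.

Step 8
Reactants: 18 methyl 3-phenylprop-2-ynoate (methyl phenylpropiolate)
Product: 19 methyl (E)-3-phenyl-2-(tributylstannyl)prop-2-enoate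
Conditions: Bu3SnH (1.1 equiv, slow addition), Pd(PPh3)4 (2 mol%), THF, 0 °C to rt
Reagents that add atoms: tributyltin hydride CCCC[SnH](CCCC)CCCC
Why: Palladium-catalysed hydrostannylation of an alkynoate is a syn addition that places tin on the carbon α to the ester, so H and Sn end up cis and phenyl and ester end up cis, which is the geometry of the target alkene.

Step 9
Reactants: 17 1-(6-iodo-5-methoxy-2,2-diphenyl-1,3-benzodioxol-4-yl)-3-phenylpropan-1-one; 19 methyl (E)-3-phenyl-2-(tributylstannyl)prop-2-enoate
Product: 20 methyl (Z)-2-[6-methoxy-2,2-diphenyl-7-(3-phenylpropanoyl)-1,3-benzodioxol-5-yl]-3-phenylprop-2-enoate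
Conditions: Pd(PPh3)4 (5 mol%), CuI (20 mol%), CsF (2 equiv), DMF, 45 °C
Reagents that add atoms: none
Why: The Stille coupling with copper(I) and fluoride assistance, established for α-stannyl acrylates and aryl iodides, forms C3a–C3 with retention of the alkene geometry while copper suppresses cine substitution.

Step 10
Reactants: 20 methyl (Z)-2-[6-methoxy-2,2-diphenyl-7-(3-phenylpropanoyl)-1,3-benzodioxol-5-yl]-3-phenylprop-2-enoate
Product: 21 methyl (Z)-2-[4-bromo-6-methoxy-2,2-diphenyl-7-(3-phenylpropanoyl)-1,3-benzodioxol-5-yl]-3-phenylprop-2-enoate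
Conditions: NBS (1.1 equiv), MeCN, 0 to 40 °C, dark
Reagents that add atoms: N-bromosuccinimide O=C1CCC(=O)N1Br
Why: Nuclear bromination of an alkoxyarene with NBS in a polar solvent can strike only the last ring C–H (future C7a), ortho to the well-aligned dioxole oxygen, because the alkene is deactivated by the ester and shielded and the four phenyl rings are far less electron rich.

Step 11
Reactants: 21 methyl (Z)-2-[4-bromo-6-methoxy-2,2-diphenyl-7-(3-phenylpropanoyl)-1,3-benzodioxol-5-yl]-3-phenylprop-2-enoate
Product: 23 (Z)-2-[4-hydroxy-6-methoxy-2,2-diphenyl-7-(3-phenylpropanoyl)-1,3-benzodioxol-5-yl]-3-phenylprop-2-enoic acid, via lithium bromoacrylate 22 (not isolated)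
Conditions: Cu(acac)2 (5 mol%), N,N'-bis(4-hydroxy-2,6-dimethylphenyl)oxalamide (5 mol%), LiOH·H2O (5 equiv), DMSO/H2O 4:1, 80 °C, argon; then 1 M HCl, 0 °C
Reagents that add atoms: lithium hydroxide [Li+].[OH-]
Why: Hydroxide first saponifies the ester, and the neighbouring carboxylate then assists the copper-catalysed Ullmann-type hydroxylation of the aryl bromide, which the para ketone also activates, as in the conversion of 2-halophenylacetic acids into 2-hydroxyphenylacetic acids; any lactone formed on acidification converges in step 12.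

Step 12
Reactants: 23 (Z)-2-[4-hydroxy-6-methoxy-2,2-diphenyl-7-(3-phenylpropanoyl)-1,3-benzodioxol-5-yl]-3-phenylprop-2-enoic acid
Product: 25 (3Z)-3-benzylidene-6,7-dihydroxy-4-methoxy-5-(3-phenylpropanoyl)-1-benzofuran-2(3H)-one, via lactone ketal 24 (not isolated)
Conditions: TFA/CH2Cl2 1:1, H2O (2 equiv), 0 °C to rt, argon
Reagents that add atoms: none
Why: Acid-catalysed lactonisation of the 2-hydroxyaryl acrylic acid (5-exo-trig at the carboxyl carbon) and hydrolysis of the diphenylmethylene ketal run in one pot, the water lost in the first feeding the second, and the Z alkene is retained because it is also the isomer that avoids a clash of phenyl with the C4 methoxy group.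

Compound list
1 | 2,5-dimethoxyphenol | COc1ccc(OC)c(O)c1 | starting material
2 | 2,5-dimethoxyphenyl N-isopropylcarbamate | COc1ccc(OC)c(OC(=O)NC(C)C)c1 | intermediate
3 | 2,5-dimethoxyphenyl N-(tert-butyldimethylsilyl)-N-isopropylcarbamate | COc1ccc(OC)c(OC(=O)N(C(C)C)[Si](C)(C)C(C)(C)C)c1 | intermediate
4 | 2-lithio-3,6-dimethoxyphenyl N-(tert-butyldimethylsilyl)-N-isopropylcarbamate | COc1ccc(OC)c(OC(=O)N(C(C)C)[Si](C)(C)C(C)(C)C)c1[Li] | intermediate
5 | 3,6-dimethoxy-2-(trimethylsilyl)phenyl N-(tert-butyldimethylsilyl)-N-isopropylcarbamate | COc1ccc(OC)c(OC(=O)N(C(C)C)[Si](C)(C)C(C)(C)C)c1[Si](C)(C)C | intermediate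
6 | 3,6-dimethoxy-2-(trimethylsilyl)phenyl N-isopropylcarbamate | COc1ccc(OC)c(OC(=O)NC(C)C)c1[Si](C)(C)C | intermediate
7 | 3,6-dimethoxy-2-(trimethylsilyl)phenol (present as its amidinium phenoxide) | COc1ccc(OC)c(O)c1[Si](C)(C)C | intermediate
8 | 3,6-dimethoxy-2-(trimethylsilyl)phenyl trifluoromethanesulfonate | COc1ccc(OC)c(OS(=O)(=O)C(F)(F)F)c1[Si](C)(C)C | intermediate
9 | 3-phenylpropanoic acid | O=C(O)CCc1ccccc1 | starting material
10 | 3,6-dimethoxybenzyne | COC1=CC=C(OC)C#C1 | intermediate
11 | 2-caesio-3,6-dimethoxyphenyl 3-phenylpropanoate | COc1ccc(OC)c(OC(=O)CCc2ccccc2)[c-]1.[Cs+] | intermediate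
12 | caesium 3,6-dimethoxy-2-(2-phenylethyl)-2H-benzo[b]oxet-2-olate | COc1ccc(OC)c2c1OC2([O-])CCc1ccccc1.[Cs+] | intermediate
13 | 1-(2-hydroxy-3,6-dimethoxyphenyl)-3-phenylpropan-1-one | COc1ccc(OC)c(O)c1C(=O)CCc1ccccc1 | intermediate
14 | 4-methoxy-3-(3-phenylpropanoyl)cyclohexa-3,5-diene-1,2-dione | COC1=C(C(=O)CCc2ccccc2)C(=O)C(=O)C=C1 | intermediate
15 | 1-(2,3-dihydroxy-6-methoxyphenyl)-3-phenylpropan-1-one | COc1ccc(O)c(O)c1C(=O)CCc1ccccc1 | intermediate
16 | 1-(5-methoxy-2,2-diphenyl-1,3-benzodioxol-4-yl)-3-phenylpropan-1-one | COc1ccc2OC(c3ccccc3)(c3ccccc3)Oc2c1C(=O)CCc1ccccc1 | intermediate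
17 | 1-(6-iodo-5-methoxy-2,2-diphenyl-1,3-benzodioxol-4-yl)-3-phenylpropan-1-one | COc1c(I)cc2OC(c3ccccc3)(c3ccccc3)Oc2c1C(=O)CCc1ccccc1 | intermediate
18 | methyl 3-phenylprop-2-ynoate | COC(=O)C#Cc1ccccc1 | starting material
19 | methyl (E)-3-phenyl-2-(tributylstannyl)prop-2-enoate (Sn trans to phenyl, ester cis to phenyl) | COC(=O)/C(=C\c1ccccc1)[Sn](CCCC)(CCCC)CCCC | intermediate
20 | methyl (Z)-2-[6-methoxy-2,2-diphenyl-7-(3-phenylpropanoyl)-1,3-benzodioxol-5-yl]-3-phenylprop-2-enoate | COC(=O)/C(=C\c1ccccc1)c1cc2OC(c3ccccc3)(c3ccccc3)Oc2c(C(=O)CCc2ccccc2)c1OC | intermediate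
21 | methyl (Z)-2-[4-bromo-6-methoxy-2,2-diphenyl-7-(3-phenylpropanoyl)-1,3-benzodioxol-5-yl]-3-phenylprop-2-enoate | COC(=O)/C(=C\c1ccccc1)c1c(Br)c2OC(c3ccccc3)(c3ccccc3)Oc2c(C(=O)CCc2ccccc2)c1OC | intermediate
22 | lithium (Z)-2-[4-bromo-6-methoxy-2,2-diphenyl-7-(3-phenylpropanoyl)-1,3-benzodioxol-5-yl]-3-phenylprop-2-enoate | [Li+].[O-]C(=O)/C(=C\c1ccccc1)c1c(Br)c2OC(c3ccccc3)(c3ccccc3)Oc2c(C(=O)CCc2ccccc2)c1OC | intermediate
23 | (Z)-2-[4-hydroxy-6-methoxy-2,2-diphenyl-7-(3-phenylpropanoyl)-1,3-benzodioxol-5-yl]-3-phenylprop-2-enoic acid | OC(=O)/C(=C\c1ccccc1)c1c(O)c2OC(c3ccccc3)(c3ccccc3)Oc2c(C(=O)CCc2ccccc2)c1OC | intermediate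
24 | 6,7-O-diphenylmethylene ketal of the target, (Z)-benzylidene | COc1c(C(=O)CCc2ccccc2)c2OC(c3ccccc3)(c3ccccc3)Oc2c2c1/C(=C/c1ccccc1)C(=O)O2 | intermediate
25 | (3Z)-3-benzylidene-6,7-dihydroxy-4-methoxy-5-(3-phenylpropanoyl)-1-benzofuran-2(3H)-one | COc1c(C(=O)CCc2ccccc2)c(O)c(O)c2c1/C(=C/c1ccccc1)C(=O)O2 | target

Total step count: 12. Longest linear sequence: 11 (steps 1 to 7 and 9 to 12; step 8 is the side branch).

Steps most likely to fail

Step 4. The aryl anion may pick up a proton before it reaches the ester carbonyl, either from bifluoride or from the α-CH2 of its own ester, so that the sequence stops at simple O-arylation. The product phenoxide may also be arylated by a second aryne. The fallback sets out from 2 and comes back at 13, replacing the aryne by directed metalation and acylation. The N-silylation and lithiation of step 2 give 3 and then aryllithium 4. This is quenched at −78 °C with N-methoxy-N-methyl-3-phenylpropanamide F1, made from 9 and MeNHOMe·HCl with EDC. Acidic work-up, which also removes the N-silyl group, should give 3,6-dimethoxy-2-(3-phenylpropanoyl)phenyl N-isopropylcarbamate F2. DBU/Et2NH in MeCN at 40 °C then frees the phenol to give 13.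

Step 5. Ligand exchange of the ketone-chelated phenol at iodine(V) may be slow. The electrophilic o-quinone may also add water or methanol at its methoxy-bearing carbon, or be oxidised further, before it is reduced. The fallback sets out from 13 and comes back at 16, replacing selective oxidation by exhaustive cleavage and ring-size-controlled reprotection. BBr3 in CH2Cl2 (−78 °C to rt) should remove both methyl groups to give 1-(2,3,6-trihydroxyphenyl)-3-phenylpropan-1-one F3. Ph2CCl2/K2CO3 under argon can bridge only the vicinal pair of hydroxyls, giving 1-(5-hydroxy-2,2-diphenyl-1,3-benzodioxol-4-yl)-3-phenylpropan-1-one F4. MeI/K2CO3 in DMF then methylates the remaining chelated hydroxyl to give 16.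

Step 10. Substitution at the last ring position may be sluggish, because that position is para to the acyl group and lies next to the twisted acrylate. Addition to the alkene or radical benzylic bromination may then compete. The fallback sets out from 20 and comes back at 21, and switches on the position with a free phenol. TFA/CH2Cl2/H2O removes the ketal to give methyl (Z)-2-[4,5-dihydroxy-2-methoxy-3-(3-phenylpropanoyl)phenyl]-3-phenylprop-2-enoate F5. NBS in MeCN at −30 °C should then brominate ortho to the unchelated C7 hydroxyl to give methyl (Z)-2-[2-bromo-3,4-dihydroxy-6-methoxy-5-(3-phenylpropanoyl)phenyl]-3-phenylprop-2-enoate F6. Ph2CCl2/K2CO3 restores the ketal to give 21.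

Further compounds
F1 | step 4 | N-methoxy-N-methyl-3-phenylpropanamide | CON(C)C(=O)CCc1ccccc1
F2 | step 4 | 3,6-dimethoxy-2-(3-phenylpropanoyl)phenyl N-isopropylcarbamate | COc1ccc(OC)c(OC(=O)NC(C)C)c1C(=O)CCc1ccccc1
F3 | step 5 | 1-(2,3,6-trihydroxyphenyl)-3-phenylpropan-1-one | Oc1ccc(O)c(O)c1C(=O)CCc1ccccc1
F4 | step 5 | 1-(5-hydroxy-2,2-diphenyl-1,3-benzodioxol-4-yl)-3-phenylpropan-1-one | Oc1ccc2OC(c3ccccc3)(c3ccccc3)Oc2c1C(=O)CCc1ccccc1
F5 | step 10 | methyl (Z)-2-[4,5-dihydroxy-2-methoxy-3-(3-phenylpropanoyl)phenyl]-3-phenylprop-2-enoate | COC(=O)/C(=C\c1ccccc1)c1cc(O)c(O)c(C(=O)CCc2ccccc2)c1OC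
F6 | step 10 | methyl (Z)-2-[2-bromo-3,4-dihydroxy-6-methoxy-5-(3-phenylpropanoyl)phenyl]-3-phenylprop-2-enoate | COC(=O)/C(=C\c1ccccc1)c1c(Br)c(O)c(O)c(C(=O)CCc2ccccc2)c1OC
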